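**Retrosynthetic overview**
1. The strategy rests on the cis-fused α-methylene-γ-butyrolactone (O–C6–C7–C11–C12), which shares its C6–C7 edge with the cycloheptane (C1, C5–C10). This motif is what a 2-(methoxycarbonyl)allyl metal gives when it adds through C7 to a C6 aldehyde.
2. The last C–C bond is C6–C7. CrCl2 acts on the open-chain bromo-enoate aldehyde 31 and closes the seven-membered ring first and the lactone second, in one flask. Desilylation then ends the route.
3. The bromo-enoate comes from a C7 aldehyde by Morita–Baylis–Hillman reaction and SN2′ bromination. Both are run while C2 is still a silylated (Z)-allylic alcohol, because an amine catalyst would isomerise the Z-enone. C7 is carried as a PMB ether, so no alkene has to be cleaved once the propenyl group is present.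
4. C9 and C10 come from a boron aldol of dioxolanyl ethyl ketone 3 with aldehyde 6, and C1 from a Cram-chelate vinyl addition. Both controls need the C5 epimer, so C5 is then corrected by oxidation and CBS reduction before the isovalerate goes on.
5. C2–C4 are built from vinyl via the aldehyde and (Z)-propenylmagnesium bromide. One double oxidation at the end unveils the Z-enone and the C6 aldehyde together.

Key step: step 22

Assumption: C1 is the carbinol carbon bearing the butenoyl group, C2 its C=O, C5 the CH–O-isovalerate, C6/C7 the lactone CH–O/CH, C8 the CH2, C9 the CHOH, C10 the CHCH3 and C11/C12/C13 the lactone C(=)/C=O/=CH2; the carbinol centres C2 (23–30) and C7 (28) are carried as epimer mixtures because both become sp2 later.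

Step 1
Reactants: 1 methyl (4R)-2,2-dimethyl-1,3-dioxolane-4-carboxylate
Product: 3 1-[(4R)-2,2-dimethyl-1,3-dioxolan-4-yl]propan-1-one, via Weinreb amide 2 (not isolated)
Conditions: MeNHOMe·HCl, i-PrMgCl, THF, −20 °C; then EtMgBr, −20 → 0 °C
Reagents that add atoms: ethylmagnesium bromide CC[Mg]Br; N,O-dimethylhydroxylamine hydrochloride CNOC.Cl (its atoms stay only in 2)
Why: The chloromagnesium amide should aminolyse ester 1 to Weinreb amide 2, whose chelated tetrahedral adduct with EtMgBr survives until work-up and so stops at ketone 3 (one-flask Weinreb ketone synthesis), while the low temperature guards the C5 centre against enolisation.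

Step 2
Reactants: 4 propane-1,3-diol
Product: 5 3-[(4-methoxybenzyl)oxy]propan-1-ol
Conditions: NaH (1 equiv), PMBCl, Bu4NI (cat.), THF–DMF, 0 °C → rt, diol in excess
Reagents that add atoms: 4-methoxybenzyl chloride COc1ccc(CCl)cc1
Why: Williamson etherification of the monoalkoxide of an excess of the symmetrical diol should give mainly the mono-ether, and no stereocentre is involved.

Step 3
Reactants: 5 3-[(4-methoxybenzyl)oxy]propan-1-ol
Product: 6 3-[(4-methoxybenzyl)oxy]propanal
Conditions: TEMPO (2,2,6,6-tetramethylpiperidine-1-oxyl, cat.), PhI(OAc)2, CH2Cl2, rt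
Reagents that add atoms: none
Why: The oxoammonium species formed from TEMPO and PhI(OAc)2 oxidises the primary alcohol and should stop at the aldehyde (TEMPO oxidation) without touching the PMB ether.

Step 4
Reactants: 3 1-[(4R)-2,2-dimethyl-1,3-dioxolan-4-yl]propan-1-one; 6 3-[(4-methoxybenzyl)oxy]propanal
Product: 8 (2S,3R)-1-[(4R)-2,2-dimethyl-1,3-dioxolan-4-yl]-3-hydroxy-5-[(4-methoxybenzyl)oxy]-2-methylpentan-1-one (5R,9R,10S), via Z-dibutylboron enolate 7 (not isolated)
Conditions: n-Bu2BOTf, i-Pr2NEt, CH2Cl2, −78 → 0 °C; 6, −78 → −20 °C; H2O2, MeOH, pH 7 buffer, 0 °C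
Reagents that add atoms: none
Why: n-Bu2BOTf and i-Pr2NEt should enolise 3 on the ethyl side to the Z-boron enolate 7, which cannot chelate and adds to 6 through a Zimmerman–Traxler chair (boron aldol reaction) to give the 9,10-syn aldol; the enolate face is fixed by the dioxolane centre, whose C5–O bond lies anti to the enolate C–O bond while the aldehyde approaches anti to the ring CH2, and this sets C10 as S and C9 as R.

Step 5
Reactants: 8 syn aldol (5R,9R,10S)
Product: 9 C9 tert-butyldimethylsilyl ether of 8 (5R,9R,10S)
Conditions: TBSOTf, 2,6-lutidine, CH2Cl2, −78 → 0 °C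
Reagents that add atoms: tert-butyldimethylsilyl triflate CC(C)(C)[Si](C)(C)OS(=O)(=O)C(F)(F)F
Why: Silyl triflate silylation with a hindered pyridine base protects the β-hydroxy ketone without retro-aldol or epimerisation, and it also removes the C9 oxygen as a chelating site for the next step.

Step 6
Reactants: 9 C9 silyl ether ketone (5R,9R,10S)
Product: 10 C1 vinyl carbinol (1S,5R,9R,10S), the tertiary alcohol that bears vinyl as the future C2 and keeps the dioxolane
Conditions: MgBr2·OEt2, CH2Cl2, −78 °C; CH2=CHMgBr (THF solution), −78 °C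
Reagents that add atoms: vinylmagnesium bromide C=C[Mg]Br
Why: Magnesium should bind the ketone oxygen and the α-oxygen O5 in a five-membered Cram chelate, so vinyl arrives from the face opposite the ring CH2 (chelation-controlled Grignard addition); the Felkin–Anh preference of C10 favours the same face, which places OH, C2, C5 and C10 on C1 as in the target, and this matched pairing exists only for the R epimer at C5.

Step 7
Reactants: 10 C1 vinyl carbinol
Product: 11 C1,C5,C6-triol (1S,5R,9R,10S)
Conditions: AcOH–H2O (4:1), rt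
Reagents that add atoms: none
Why: Mild acid hydrolysis cleaves the terminal isopropylidene acetal faster than the hindered secondary TBS ether or the PMB ether (acetal hydrolysis), and no stereocentre is touched.

Step 8
Reactants: 11 triol
Product: 12 C6 triethylsilyl ether of 11 (1S,5R,9R,10S)
Conditions: TESCl (1.05 equiv), imidazole, CH2Cl2, −30 °C
Reagents that add atoms: chlorotriethylsilane CC[Si](Cl)(CC)CC
Why: Imidazole-promoted silylation follows steric access, so the primary C6 hydroxyl should react before the neopentyl-type secondary C5 and the tertiary C1 hydroxyls.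

Step 9
Reactants: 12 C6 silyl ether diol
Product: 13 C5 ketone (1S,9R,10S) that keeps the free C1 hydroxyl
Conditions: DMP, NaHCO3, CH2Cl2, 0 °C → rt
Reagents that add atoms: none
Why: Dess–Martin oxidation converts the only oxidisable carbinol (C5) into the ketone without cleaving the diol, which erases the relay configuration at C5 while the tertiary C1 alcohol cannot react.

Step 10
Reactants: 13 C5 ketone
Product: 14 C1,C6-bis(triethylsilyl) C5 ketone (1S,9R,10S)
Conditions: TESOTf, 2,6-lutidine, CH2Cl2, −78 → 0 °C
Reagents that add atoms: triethylsilyl triflate CC[Si](CC)(CC)OS(=O)(=O)C(F)(F)F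
Why: The silyl triflate is reactive enough for the tertiary alcohol, which here has two sp2 neighbours, and the weak base should not enolise the ketone (silyl triflate silylation).

Step 11
Reactants: 14 bis-silyl C5 ketone
Product: 15 C5 alcohol (1S,5S,9R,10S)
Conditions: (R)-B-methyl-CBS oxazaborolidine from (R)-diphenylprolinol (C18H20BNO, 0.3 equiv), catecholborane, toluene, −78 → −40 °C; MeOH, then aqueous work-up
Reagents that add atoms: none
Why: In the Corey–Bakshi–Shibata reduction the ketone binds with the quaternary C1 side as the large group, so the (R)-catalyst should deliver hydride to give 5S; the polar Felkin–Anh model with the C1–OSi bond anti to hydride favours the same sense, and catecholborane at low temperature spares the vinyl group.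

Step 12
Reactants: 15 C5 alcohol; 16 isovaleryl chloride
Product: 17 C5 isovalerate (1S,5S,9R,10S)
Conditions: pyridine, 4-(dimethylamino)pyridine (cat.), CH2Cl2, 0 °C → rt
Reagents that add atoms: none
Why: DMAP-catalysed acylation esterifies the only free hydroxyl with retention at C5, since the C–O bond is not broken.

Step 13
Reactants: 17 C5 isovalerate
Product: 19 C2 aldehyde (1S,5S,9R,10S), via secondary ozonide 18 (not isolated)
Conditions: O3, CH2Cl2, −78 °C (Sudan red 7B end point); Me2S, −78 °C → rt
Reagents that add atoms: ozone [O-][O+]=O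
Why: The vinyl group is the only alkene in 17, so ozonolysis with reductive work-up should give the non-enolisable α-silyloxy aldehyde, and the indicator dye stops the reaction before the anisyl ring is attacked.

Step 14
Reactants: 19 C2 aldehyde; 20 (Z)-1-bromoprop-1-ene
Product: 23 C2 (Z)-prop-1-enyl carbinol (C2 epimers; C1 C5 C9 C10 unchanged), via (Z)-prop-1-enyllithium 21 (not isolated), via (Z)-prop-1-enylmagnesium bromide 22 (not isolated)
Conditions: 20, t-BuLi (2 equiv), Et2O, −78 °C; MgBr2·OEt2, −78 °C; 19, Et2O–THF, −78 °C; sat. NH4Cl at −78 °C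
Reagents that add atoms: none
Why: Bromine–lithium exchange and transmetalation both retain the alkene geometry, and the alkenyl Grignard reagent at −78 °C should add to the aldehyde much faster than to the isovalerate (1,2-addition); the cold quench suppresses acyl and silyl migration, and the new C2 centre need not be controlled.

Step 15
Reactants: 23 C2 carbinol
Product: 24 C1,C2,C6-tris(triethylsilyl) ether (C2 epimers)
Conditions: TESOTf, 2,6-lutidine, CH2Cl2, −78 → 0 °C
Reagents that add atoms: triethylsilyl triflate CC[Si](CC)(CC)OS(=O)(=O)C(F)(F)F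
Why: Non-basic silyl triflate silylation caps the hindered allylic alcohol, and any material in which the C1 silyl group had moved to O2 in step 14 converges on the same tris-silyl ether.

Step 16
Reactants: 24 tris-silyl PMB ether
Product: 25 C7 primary alcohol
Conditions: DDQ, CH2Cl2–pH 7 phosphate buffer (10:1), 0 °C
Reagents that add atoms: none
Why: DDQ removes a benzylic hydride from the electron-rich PMB ether and water collapses the oxocarbenium ion (oxidative PMB cleavage), while the buffer protects the triethylsilyl ethers from the acidic hydroquinone.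

Step 17
Reactants: 25 C7 alcohol
Product: 26 C7 aldehyde
Conditions: DMP, NaHCO3, CH2Cl2, 0 °C → rt
Reagents that add atoms: none
Why: Buffered Dess–Martin oxidation of the single free alcohol gives the β-silyloxy aldehyde under conditions too mild for β-elimination.

Step 18
Reactants: 26 C7 aldehyde; 27 methyl acrylate
Product: 28 Morita–Baylis–Hillman adduct, methyl 2-(1-hydroxyalkyl)acrylate at C7 (C7 and C2 epimers)
Conditions: 27 (neat, excess), quinuclidine (1-azabicyclo[2.2.2]octane, 0.5 equiv), MeOH (1 equiv), rt
Reagents that add atoms: none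
Why: The amine adds to methyl acrylate, the zwitterionic enolate attacks the unbranched C7 aldehyde and the amine is then lost (Morita–Baylis–Hillman reaction); the substrate holds no enone that the amine could isomerise, and the C7 carbinol centre is erased in step 19.

Step 19
Reactants: 28 Morita–Baylis–Hillman adduct
Product: 29 (Z)-2-(bromomethyl)enoate, tris(triethylsilyl) ether
Conditions: NBS, Me2S, CH2Cl2, 0 °C → rt
Reagents that add atoms: N-bromosuccinimide O=C1CCC(=O)N1Br
Why: The sulfonium reagent formed from NBS and Me2S activates the C7 hydroxyl and bromide attacks the terminal methylene C13 with allylic transposition (SN2′ bromination of Baylis–Hillman adducts), so both C7 epimers should give the trisubstituted enoate with C8 trans to the ester under near-neutral conditions.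

Step 20
Reactants: 29 tris-silyl bromide
Product: 30 C2,C6-diol that keeps the C1 triethylsilyl and C9 tert-butyldimethylsilyl ethers
Conditions: pyridinium p-toluenesulfonate (0.1 equiv), MeOH–CH2Cl2 (1:4), −10 → 0 °C; product used at once
Reagents that add atoms: none
Why: Acid-catalysed methanolysis of silyl ethers depends on access to silicon, so the primary C6 and secondary C2 triethylsilyl ethers should be lost while the buried tertiary C1 triethylsilyl ether and the TBS ether remain.

Step 21
Reactants: 30 diol
Product: 31 open-chain keto aldehyde, the ring-closure precursor (C6 aldehyde, Z-enone, (Z)-bromomethyl enoate; C5 now labelled R because CHO outranks C1, geometry unchanged)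
Conditions: DMP (3 equiv), NaHCO3, CH2Cl2, 0 °C → rt
Reagents that add atoms: none
Why: One buffered Dess–Martin oxidation converts both carbinols, merging the C2 epimers into the Z-enone without isomerisation and giving the α-acyloxy aldehyde without epimerisation.

Step 22
Reactants: 31 open-chain keto aldehyde
Product: 34 bis-silyl ether of the target (C9 tert-butyldimethylsilyl and C1 triethylsilyl; 1S,5S,6R,7S,9R,10S), via allylchromium dichloride 32 (not isolated), via chromium alkoxide 33 (not isolated)
Conditions: CrCl2 (8 equiv), 4 Å molecular sieves, THF, rt, syringe-pump addition of 31 to about 2 mM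
Reagents that add atoms: none
Why: Two equivalents of CrCl2 should reduce the C13–Br bond of 31 to the σ-allylchromium species 32, whose double-bond isomers interconvert by 1,3-metal shift, and its γ-carbon C7 then adds to the chromium-bound C6 aldehyde through a six-membered chair before alkoxide 33 attacks the adjacent methyl ester and expels methoxide. The closest known reaction type is the intramolecular Nozaki–Hiyama allylation of aldehydes by 2-(bromomethyl)acrylates, which delivers carbocycle-fused α-methylene-γ-butyrolactones. The cycloheptane closes in a 7-exo-trig mode at the aldehyde carbon and the lactone in a 5-exo-trig addition–elimination at the ester carbonyl. The C6/C7 relationship is set by the chair, because the favoured allylchromium geometry keeps C8 trans to the ester and therefore axial on C7, which gives the syn adduct with H6 and H7 cis, that is the cis ring fusion that lactonises readily. The absolute sense at C6 and C7 is set by C5, because the tether holds C1 gauche to the incoming C7 and, of the two rotamers left, the one with the C5–O bond antiperiplanar to the metal-bound C6=O dipole (Cornforth-type arrangement) exposes the face that puts O6 trans to O5 on the new ring as in the target, and this is the least secure element. The step needs γ- over α-attack (which would require a nine-membered ring), the aldehyde over the C2 ketone (a six-membered closure) and over the two ester carbonyls, and cyclisation over oligomerisation; these should be secured by the cyclic transition state, by the aldehyde preference of allylchromium reagents reinforced by the neopentyl and conjugated nature of C2, and by slow addition at high dilution.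

Step 23
Reactants: 34 bis-silyl lactone
Product: 35 target CNP0186412.2 (1S,5S,6R,7S,9R,10S)
Conditions: HF·pyridine, excess pyridine, THF, 0 °C → rt
Reagents that add atoms: none
Why: Pyridine-buffered fluoride cleaves both Si–O bonds (fluoride desilylation) at a mildly acidic pH that should not isomerise the Z-enone, shift the isovalerate or add to the α-methylene lactone.

**Compound list**
1 | methyl (4R)-2,2-dimethyl-1,3-dioxolane-4-carboxylate | COC(=O)[C@H]1COC(C)(C)O1 | starting material
2 | (4R)-N-methoxy-N,2,2-trimethyl-1,3-dioxolane-4-carboxamide (not isolated) | CON(C)C(=O)[C@H]1COC(C)(C)O1 | intermediate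
3 | 1-[(4R)-2,2-dimethyl-1,3-dioxolan-4-yl]propan-1-one | CCC(=O)[C@H]1COC(C)(C)O1 | intermediate
4 | propane-1,3-diol | OCCCO | starting material
5 | 3-[(4-methoxybenzyl)oxy]propan-1-ol | COc1ccc(COCCCO)cc1 | intermediate
6 | 3-[(4-methoxybenzyl)oxy]propanal | COc1ccc(COCCC=O)cc1 | intermediate
7 | Z-dibutylboron enolate of 3 (not isolated) | C/C=C(\OB(CCCC)CCCC)[C@H]1COC(C)(C)O1 | intermediate
8 | syn aldol (5R,9R,10S) | COc1ccc(COCC[C@@H](O)[C@H](C)C(=O)[C@H]2COC(C)(C)O2)cc1 | intermediate
9 | C9 TBS ether of 8 | COc1ccc(COCC[C@@H](O[Si](C)(C)C(C)(C)C)[C@H](C)C(=O)[C@H]2COC(C)(C)O2)cc1 | intermediate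
10 | C1 vinyl carbinol (1S,5R,9R,10S) | COc1ccc(COCC[C@@H](O[Si](C)(C)C(C)(C)C)[C@H](C)[C@@](O)(C=C)[C@H]2COC(C)(C)O2)cc1 | intermediate
11 | C1,C5,C6-triol (1S,5R,9R,10S) | COc1ccc(COCC[C@@H](O[Si](C)(C)C(C)(C)C)[C@H](C)[C@@](O)(C=C)[C@H](O)CO)cc1 | intermediate
12 | C6 TES ether of 11 | COc1ccc(COCC[C@@H](O[Si](C)(C)C(C)(C)C)[C@H](C)[C@@](O)(C=C)[C@H](O)CO[Si](CC)(CC)CC)cc1 | intermediate
13 | C5 ketone, free C1–OH (1S,9R,10S) | COc1ccc(COCC[C@@H](O[Si](C)(C)C(C)(C)C)[C@H](C)[C@@](O)(C=C)C(=O)CO[Si](CC)(CC)CC)cc1 | intermediate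
14 | C1,C6-bis-TES C5 ketone | COc1ccc(COCC[C@@H](O[Si](C)(C)C(C)(C)C)[C@H](C)[C@@](O[Si](CC)(CC)CC)(C=C)C(=O)CO[Si](CC)(CC)CC)cc1 | intermediate
15 | C5 alcohol (1S,5S,9R,10S) | COc1ccc(COCC[C@@H](O[Si](C)(C)C(C)(C)C)[C@H](C)[C@@](O[Si](CC)(CC)CC)(C=C)[C@@H](O)CO[Si](CC)(CC)CC)cc1 | intermediate
16 | isovaleryl chloride | CC(C)CC(Cl)=O | starting material
17 | C5 isovalerate (1S,5S,9R,10S) | COc1ccc(COCC[C@@H](O[Si](C)(C)C(C)(C)C)[C@H](C)[C@@](O[Si](CC)(CC)CC)(C=C)[C@@H](OC(=O)CC(C)C)CO[Si](CC)(CC)CC)cc1 | intermediate
18 | secondary ozonide of 17 (not isolated) | COc1ccc(COCC[C@@H](O[Si](C)(C)C(C)(C)C)[C@H](C)[C@@](O[Si](CC)(CC)CC)(C2OCOO2)[C@@H](OC(=O)CC(C)C)CO[Si](CC)(CC)CC)cc1 | intermediate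
19 | C2 aldehyde (1S,5S,9R,10S) | COc1ccc(COCC[C@@H](O[Si](C)(C)C(C)(C)C)[C@H](C)[C@@](O[Si](CC)(CC)CC)(C=O)[C@@H](OC(=O)CC(C)C)CO[Si](CC)(CC)CC)cc1 | intermediate
20 | (Z)-1-bromoprop-1-ene | C/C=C\Br | starting material
21 | (Z)-prop-1-enyllithium (not isolated) | C/C=C\[Li] | intermediate
22 | (Z)-prop-1-enylmagnesium bromide (not isolated) | C/C=C\[Mg]Br | intermediate
23 | C2 (Z)-propenyl carbinol, C2 epimers | COc1ccc(COCC[C@@H](O[Si](C)(C)C(C)(C)C)[C@H](C)[C@@](O[Si](CC)(CC)CC)(C(O)/C=C\C)[C@@H](OC(=O)CC(C)C)CO[Si](CC)(CC)CC)cc1 | intermediate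
24 | C1,C2,C6-tris-TES ether | COc1ccc(COCC[C@@H](O[Si](C)(C)C(C)(C)C)[C@H](C)[C@@](O[Si](CC)(CC)CC)(C(O[Si](CC)(CC)CC)/C=C\C)[C@@H](OC(=O)CC(C)C)CO[Si](CC)(CC)CC)cc1 | intermediate
25 | C7 primary alcohol | OCC[C@@H](O[Si](C)(C)C(C)(C)C)[C@H](C)[C@@](O[Si](CC)(CC)CC)(C(O[Si](CC)(CC)CC)/C=C\C)[C@@H](OC(=O)CC(C)C)CO[Si](CC)(CC)CC | intermediate
26 | C7 aldehyde | O=CC[C@@H](O[Si](C)(C)C(C)(C)C)[C@H](C)[C@@](O[Si](CC)(CC)CC)(C(O[Si](CC)(CC)CC)/C=C\C)[C@@H](OC(=O)CC(C)C)CO[Si](CC)(CC)CC | intermediate
27 | methyl acrylate | C=CC(=O)OC | starting material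
28 | Morita–Baylis–Hillman adduct, C7 and C2 epimers | C=C(C(=O)OC)C(O)C[C@@H](O[Si](C)(C)C(C)(C)C)[C@H](C)[C@@](O[Si](CC)(CC)CC)(C(O[Si](CC)(CC)CC)/C=C\C)[C@@H](OC(=O)CC(C)C)CO[Si](CC)(CC)CC | intermediate
29 | (Z)-2-(bromomethyl)enoate, tris-TES ether | COC(=O)/C(CBr)=C/C[C@@H](O[Si](C)(C)C(C)(C)C)[C@H](C)[C@@](O[Si](CC)(CC)CC)(C(O[Si](CC)(CC)CC)/C=C\C)[C@@H](OC(=O)CC(C)C)CO[Si](CC)(CC)CC | intermediate
30 | C2,C6-diol bromide | COC(=O)/C(CBr)=C/C[C@@H](O[Si](C)(C)C(C)(C)C)[C@H](C)[C@@](O[Si](CC)(CC)CC)(C(O)/C=C\C)[C@@H](OC(=O)CC(C)C)CO | intermediate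
31 | ring-closure precursor (C6 aldehyde, Z-enone, bromomethyl enoate) | COC(=O)/C(CBr)=C/C[C@@H](O[Si](C)(C)C(C)(C)C)[C@H](C)[C@@](O[Si](CC)(CC)CC)(C(=O)/C=C\C)[C@H](C=O)OC(=O)CC(C)C | intermediate
32 | σ-allylchromium dichloride from 31 (not isolated, alkene geometry fluxional) | COC(=O)C(C[Cr](Cl)Cl)=CC[C@@H](O[Si](C)(C)C(C)(C)C)[C@H](C)[C@@](O[Si](CC)(CC)CC)(C(=O)/C=C\C)[C@H](C=O)OC(=O)CC(C)C | intermediate
33 | ring-closed chromium alkoxide of the C6 hydroxy ester (not isolated) | C=C(C(=O)OC)[C@@H]1C[C@@H](O[Si](C)(C)C(C)(C)C)[C@H](C)[C@@](O[Si](CC)(CC)CC)(C(=O)/C=C\C)[C@@H](OC(=O)CC(C)C)[C@@H]1O[Cr](Cl)Cl | intermediate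
34 | bis-silyl ether of the target (C9 TBS, C1 TES) | C=C1C(=O)O[C@@H]2[C@H]1C[C@@H](O[Si](C)(C)C(C)(C)C)[C@H](C)[C@@](O[Si](CC)(CC)CC)(C(=O)/C=C\C)[C@H]2OC(=O)CC(C)C | intermediate
35 | CNP0186412.2 | C=C1C(=O)O[C@@H]2[C@H]1C[C@@H](O)[C@H](C)[C@@](O)(C(=O)/C=C\C)[C@H]2OC(=O)CC(C)C | target

**Step count**
- Total step count: 23.
- Longest linear sequence: 22 steps (4 → 5 → 6 → 8 → … → 35, steps 2–23).

**Steps most likely to fail**

Step 22
- What may go wrong: attack on the wrong face of the C6 aldehyde; competing closure of C7 onto the C2 ketone; Z to E isomerisation of the enone by the trivalent chromium halides that build up; or protonation of the allylchromium species before ring closure.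
- Fallback: the rings are closed before the enone exists, so C2 is an sp3 centre that cannot compete or isomerise and the environment around C1 is different.
- Path: from 29 only the primary silyl ether is cleaved (pyridinium p-toluenesulfonate, MeOH–CH2Cl2, −20 °C, short time) to give the C6 primary alcohol F1. Buffered DMP gives the C6 aldehyde with C2 still silylated F2, and CrCl2 in dilute THF closes both rings to the tris-silyl lactone F3. Pyridinium p-toluenesulfonate in MeOH frees the secondary allylic alcohol F4, and DMP oxidation returns to the route at 34.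

Step 20
- What may go wrong: loss of the tertiary C1 silyl ether along with the other two; incomplete cleavage at the hindered C2 ether; and migration of the isovaleryl group from O5 to the freed O6.
- Fallback: no differentiation between the three triethylsilyl ethers is required, and C1 is left unprotected.
- Path: from 29 all three are removed (pyridinium p-toluenesulfonate, MeOH, rt; the TBS ether stays) to give the C1,C2,C6-triol F5. DMP oxidises the two oxidisable carbinols to the hydroxy keto aldehyde F6. The CrCl2 cyclisation, which tolerates a free tertiary hydroxyl, gives the C9 silyl ether lactone F7, and HF·pyridine rejoins the route at 35.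

Step 18
- What may go wrong: very slow addition to the aldehyde, and β-elimination of the C9 silyloxy group during long exposure to the amine.
- Fallback: an aldol reaction followed by selenoxide elimination replaces amine catalysis.
- Path: from 26 the lithium enolate of methyl 2-(phenylselanyl)propanoate (LDA, THF, −78 °C) adds to the aldehyde to give the α-selanyl β-hydroxy ester F8. Oxidation with H2O2 and pyridine in CH2Cl2 at 0 °C triggers syn elimination toward the methyl group, away from the carbinol carbon, and rejoins the route at 28.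

Further compounds
F1 | step 22 | C6 primary alcohol, C1 and C2 TES ethers kept | COC(=O)/C(CBr)=C/C[C@@H](O[Si](C)(C)C(C)(C)C)[C@H](C)[C@@](O[Si](CC)(CC)CC)(C(O[Si](CC)(CC)CC)/C=C\C)[C@@H](OC(=O)CC(C)C)CO
F2 | step 22 | C6 aldehyde with C2 still silylated | COC(=O)/C(CBr)=C/C[C@@H](O[Si](C)(C)C(C)(C)C)[C@H](C)[C@@](O[Si](CC)(CC)CC)(C(O[Si](CC)(CC)CC)/C=C\C)[C@H](C=O)OC(=O)CC(C)C
F3 | step 22 | tris-silyl lactone | C=C1C(=O)O[C@@H]2[C@H]1C[C@@H](O[Si](C)(C)C(C)(C)C)[C@H](C)[C@@](O[Si](CC)(CC)CC)(C(O[Si](CC)(CC)CC)/C=C\C)[C@H]2OC(=O)CC(C)C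
F4 | step 22 | lactone with free C2 allylic alcohol | C=C1C(=O)O[C@@H]2[C@H]1C[C@@H](O[Si](C)(C)C(C)(C)C)[C@H](C)[C@@](O[Si](CC)(CC)CC)(C(O)/C=C\C)[C@H]2OC(=O)CC(C)C
F5 | step 20 | C1,C2,C6-triol bromide | COC(=O)/C(CBr)=C/C[C@@H](O[Si](C)(C)C(C)(C)C)[C@H](C)[C@@](O)(C(O)/C=C\C)[C@@H](OC(=O)CC(C)C)CO
F6 | step 20 | hydroxy keto aldehyde with free C1–OH | COC(=O)/C(CBr)=C/C[C@@H](O[Si](C)(C)C(C)(C)C)[C@H](C)[C@@](O)(C(=O)/C=C\C)[C@H](C=O)OC(=O)CC(C)C
F7 | step 20 | C9 silyl ether lactone with free C1–OH | C=C1C(=O)O[C@@H]2[C@H]1C[C@@H](O[Si](C)(C)C(C)(C)C)[C@H](C)[C@@](O)(C(=O)/C=C\C)[C@H]2OC(=O)CC(C)C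
F8 | step 18 | α-selanyl β-hydroxy ester | COC(=O)C(C)([Se]c1ccccc1)C(O)C[C@@H](O[Si](C)(C)C(C)(C)C)[C@H](C)[C@@](O[Si](CC)(CC)CC)(C(O[Si](CC)(CC)CC)/C=C\C)[C@@H](OC(=O)CC(C)C)CO[Si](CC)(CC)CC
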